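**Retrosynthetic overview**
- Prestegane A ⇒ its O-benzyl ether ⇒ C3–C7 bond: trans-selective enolate benzylation of (R)-4-(3,4-dimethoxybenzyl)butyrolactone with 3-benzyloxy-4-methoxybenzyl bromide.
- That lactone (O1, C2 carbonyl, C3, C4, C5; the final ring, formed second) ⇒ (R)-2-(3,4-dimethoxybenzyl)succinic acid 1-methyl ester; the ester carbon becomes C5 and the acid carbon C2.
- Feature used: the benzylic carbon C7', between the 3,4-dimethoxyphenyl ring and C4, can carry a temporary oxygen. As a ketone it makes C4 the enolisable α-carbon of a β-keto ester; as a carbinol it closes a throwaway γ-aryl lactone (formed first) onto the future C2 carboxyl, and hydrogenolysis of C7'–O then leaves only the C4 configuration.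
- Temporary lactone ⇒ racemic dimethyl 2-(3,4-dimethoxybenzoyl)succinate by asymmetric transfer hydrogenation with dynamic kinetic resolution ⇒ β-keto ester + methyl bromoacetate ⇒ 3',4'-dimethoxyacetophenone + dimethyl carbonate.

Key step: step 3

Remark: the (S,S)-TsDPEN catalyst is assumed to follow the usual aryl ketone model and give the (S)-benzylic carbinol with syn selectivity; should the sense prove opposite, the mirror-image catalyst is used.

**Step 1**
Reactants: 1 3',4'-dimethoxyacetophenone; 2 dimethyl carbonate
Product: 3 methyl 3-(3,4-dimethoxyphenyl)-3-oxopropanoate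
Conditions: NaH, (MeO)2CO, toluene, reflux; then aq. HCl
Reagents that add atoms: none
Why: Crossed Claisen condensation of the ketone enolate with the non-enolisable carbonate, driven by irreversible deprotonation of the β-keto ester formed.

**Step 2**
Reactants: 3 methyl 3-(3,4-dimethoxyphenyl)-3-oxopropanoate; 4 methyl bromoacetate
Product: 5 racemic dimethyl 2-(3,4-dimethoxybenzoyl)succinate
Conditions: K2CO3, acetone, rt
Reagents that add atoms: none
Why: SN2 C-alkylation of the stabilised β-keto ester enolate by the reactive α-bromo ester, with mild carbonate base and one equivalent of bromide limiting dialkylation; the racemate is what the next step needs.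

**Step 3**
Reactants: 5 racemic dimethyl 2-(3,4-dimethoxybenzoyl)succinate
Product: 7 methyl (2S,3S)-2-(3,4-dimethoxyphenyl)-5-oxotetrahydrofuran-3-carboxylate (trans), via syn hydroxy diester 6 (not isolated)
Conditions: RuCl(p-cymene)[(S,S)-TsDPEN] (1 mol%), HCO2H/NEt3 (5:2), DMF, 40 °C
Reagents that add atoms: none
Why: The Ru–H/N–H species generated from formate transfers hydride and proton to the aryl ketone through an outer-sphere six-membered transition state (Noyori–Ikariya asymmetric transfer hydrogenation), forming the C7'–H bond. The closest known reaction type is the transfer-hydrogenative dynamic kinetic resolution of α-substituted β-keto esters, to which 2-aroylsuccinates belong. The hydroxyl of 6 then attacks the distal CH2CO2Me ester in a 5-exo-trig acyl substitution that expels methanol and closes the lactone, the proximal ester being out of reach because it would need a four-membered ring. The carbinol centre (lactone C2, S) is set by the catalyst through the aryl/p-cymene CH–π contact, as for acetophenone; the adjacent centre (lactone C3, S, the future C4 of the target) is set because the enantiomers of 5 interconvert through the enol in the HCO2H/NEt3 medium and the catalyst reduces faster the one that leads to the syn hydroxy ester, hence the trans lactone. The selectivity needed is syn over anti, because once C7' is deoxygenated any cis lactone would turn into the enantiomer of 8. The acidic proton between ketone and ester secures fast racemisation, and the trans lactone is to be freed from cis isomer by recrystallisation or chromatography before step 4.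

**Step 4**
Reactants: 7 methyl (2S,3S)-2-(3,4-dimethoxyphenyl)-5-oxotetrahydrofuran-3-carboxylate
Product: 8 (R)-4-(3,4-dimethoxyphenyl)-3-(methoxycarbonyl)butanoic acid
Conditions: H2 (4 atm), 10% Pd/C, AcOH, 50 °C
Reagents that add atoms: none
Why: Catalytic hydrogenolysis of the benzylic lactone C–O bond, eased by the electron-rich aryl ring; the α-ester stereocentre is not touched and its descriptor changes from S to R only because the CIP priorities change.

**Step 5**
Reactants: 8 (R)-4-(3,4-dimethoxyphenyl)-3-(methoxycarbonyl)butanoic acid
Product: 11 (R)-4-(3,4-dimethoxybenzyl)dihydrofuran-2(3H)-one, via potassium carboxylate 9 (not isolated), via hydroxy acid 10 (not isolated)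
Conditions: KOH (1.0 equiv), EtOH, 0 °C; NaBH4, CaCl2, EtOH, −10 °C → rt; then 2 M HCl, rt
Reagents that add atoms: none
Why: Chemoselective borohydride reduction, since Ca(BH4)2 made in the flask reduces the methyl ester but not the carboxylate salt, and acidification lactonises the γ-hydroxy acid (5-exo-trig) with the stereocentre unchanged.

**Step 6**
Reactants: 12 3-(benzyloxy)-4-methoxybenzaldehyde
Product: 13 [3-(benzyloxy)-4-methoxyphenyl]methanol
Conditions: NaBH4, MeOH, 0 °C; then aq. HCl
Reagents that add atoms: none
Why: Plain borohydride reduction of an aromatic aldehyde; the benzyl ether is inert.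

**Step 7**
Reactants: 13 [3-(benzyloxy)-4-methoxyphenyl]methanol
Product: 14 2-(benzyloxy)-4-(bromomethyl)-1-methoxybenzene
Conditions: PBr3, CH2Cl2, 0 °C
Reagents that add atoms: phosphorus tribromide, BrP(Br)Br
Why: Conversion of a benzylic alcohol into the bromide by bromide displacement of the intermediate bromophosphite; the bromide is used without storage.

**Step 8**
Reactants: 11 (R)-4-(3,4-dimethoxybenzyl)dihydrofuran-2(3H)-one; 14 2-(benzyloxy)-4-(bromomethyl)-1-methoxybenzene
Product: 16 (3R,4R)-3-[3-(benzyloxy)-4-methoxybenzyl]-4-(3,4-dimethoxybenzyl)dihydrofuran-2(3H)-one, via lithium enolate 15 (not isolated)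
Conditions: LiN(SiMe3)2, THF, −78 °C; then 14, DMPU, −78 → −20 °C
Reagents that add atoms: none
Why: Kinetic lactone enolate alkylation (SN2 on the benzylic bromide); the electrophile approaches the face anti to the C4 benzyl group (1,2-induction in the five-membered ring), which sets C3 as R, trans to C4.

**Step 9**
Reactants: 16 (3R,4R)-3-[3-(benzyloxy)-4-methoxybenzyl]-4-(3,4-dimethoxybenzyl)dihydrofuran-2(3H)-one
Product: 17 Prestegane A, (3R,4R)-4-(3,4-dimethoxybenzyl)-3-(3-hydroxy-4-methoxybenzyl)dihydrofuran-2(3H)-one
Conditions: H2 (1 atm), 10% Pd/C, EtOAc, rt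
Reagents that add atoms: none
Why: Hydrogenolysis of the aryl benzyl ether; the lactone C5–O bond is not benzylic and the methyl ethers and both stereocentres are inert.

**Compound list**
1 | 3',4'-dimethoxyacetophenone | CC(=O)c1ccc(OC)c(OC)c1 | starting material
2 | dimethyl carbonate | COC(=O)OC | starting material
3 | methyl 3-(3,4-dimethoxyphenyl)-3-oxopropanoate | COC(=O)CC(=O)c1ccc(OC)c(OC)c1 | intermediate
4 | methyl bromoacetate | COC(=O)CBr | starting material
5 | racemic dimethyl 2-(3,4-dimethoxybenzoyl)succinate | COC(=O)CC(C(=O)OC)C(=O)c1ccc(OC)c(OC)c1 | intermediate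
6 | dimethyl (S)-2-[(S)-(3,4-dimethoxyphenyl)(hydroxy)methyl]succinate (syn hydroxy diester) | COC(=O)[C@@H](CC(=O)OC)[C@H](O)c1ccc(OC)c(OC)c1 | intermediate
7 | methyl (2S,3S)-2-(3,4-dimethoxyphenyl)-5-oxotetrahydrofuran-3-carboxylate | COC(=O)[C@H]1CC(=O)O[C@@H]1c1ccc(OC)c(OC)c1 | intermediate
8 | (R)-4-(3,4-dimethoxyphenyl)-3-(methoxycarbonyl)butanoic acid | COC(=O)[C@H](Cc1ccc(OC)c(OC)c1)CC(=O)O | intermediate
9 | potassium (R)-4-(3,4-dimethoxyphenyl)-3-(methoxycarbonyl)butanoate | COC(=O)[C@H](Cc1ccc(OC)c(OC)c1)CC(=O)[O-].[K+] | intermediate
10 | (R)-4-(3,4-dimethoxyphenyl)-3-(hydroxymethyl)butanoic acid | OC[C@H](Cc1ccc(OC)c(OC)c1)CC(=O)O | intermediate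
11 | (R)-4-(3,4-dimethoxybenzyl)dihydrofuran-2(3H)-one | O=C1C[C@@H](Cc2ccc(OC)c(OC)c2)CO1 | intermediate
12 | 3-(benzyloxy)-4-methoxybenzaldehyde | COc1ccc(C=O)cc1OCc1ccccc1 | starting material
13 | [3-(benzyloxy)-4-methoxyphenyl]methanol | COc1ccc(CO)cc1OCc1ccccc1 | intermediate
14 | 2-(benzyloxy)-4-(bromomethyl)-1-methoxybenzene | COc1ccc(CBr)cc1OCc1ccccc1 | intermediate
15 | lithium enolate of 11, lithium (R)-3-(3,4-dimethoxybenzyl)-2,3-dihydrofuran-5-olate | [Li+].[O-]C1=C[C@@H](Cc2ccc(OC)c(OC)c2)CO1 | intermediate
16 | (3R,4R)-3-[3-(benzyloxy)-4-methoxybenzyl]-4-(3,4-dimethoxybenzyl)dihydrofuran-2(3H)-one | COc1ccc(C[C@H]2C(=O)OC[C@@H]2Cc2ccc(OC)c(OC)c2)cc1OCc1ccccc1 | intermediate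
17 | Prestegane A | COc1ccc(C[C@H]2C(=O)OC[C@@H]2Cc2ccc(OC)c(OC)c2)cc1O | target

Total step count: 9
Longest linear sequence: 7 (steps 1, 2, 3, 4, 5, 8, 9)

**Steps most likely to fail**

Step 3. The syn/anti discrimination may be insufficient, or racemisation of 5 may be too slow relative to reduction of the electron-rich aryl ketone, so that the lactone carries the ring carbon that becomes C4 in low stereochemical purity. The fallback sets out from lactone 7 in whatever isomeric purity it is obtained and moves the stereo-determining event to an alkene hydrogenation. NaOMe in MeOH at reflux, then acid work-up, should open the lactone by E1cB elimination (the second half of a Stobbe condensation) to (E)-4-(3,4-dimethoxyphenyl)-3-(methoxycarbonyl)but-3-enoic acid F1. Asymmetric hydrogenation of its sodium salt with [Rh(cod)(Et-DuPHOS)]BF4 (ligand enantiomer chosen for the R acid), H2, MeOH should then give the half ester, and the route is rejoined at 8.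

Step 4. Cleavage of the benzylic C–O bond on the catalyst surface may be sluggish, or acid-promoted ionisation followed by β-elimination toward the α-ester carbon may erode its configuration. The fallback sets out from 7 and replaces surface hydrogenolysis by ionic hydrogenation: Et3SiH, CF3CO2H, CH2Cl2, 0 °C → rt. The acid ionises the lactone C–O bond to the dimethoxybenzylic cation and the silane traps it with hydride. It makes no new compound (F0) and comes back to the route at 8.

Step 5. Chemoselectivity between ester and carboxylate may be incomplete (unreduced ester or over-reduction), or the centre α to the ester may partly epimerise during salt formation. The fallback sets out from 8 and gives up the differentiation. LiAlH4 in THF should reduce both carboxyl groups to (R)-2-(3,4-dimethoxybenzyl)butane-1,4-diol F2. Fétizon oxidation (Ag2CO3 on Celite, toluene, reflux) then oxidises the less hindered CH2CH2OH terminus first, and the lactol is oxidised on to the β-substituted lactone, rejoining the route at 11.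

**Further compounds**
F1 | step 3 | (E)-4-(3,4-dimethoxyphenyl)-3-(methoxycarbonyl)but-3-enoic acid | COC(=O)/C(CC(=O)O)=C/c1ccc(OC)c(OC)c1
F0 | step 4 | none | none
F2 | step 5 | (R)-2-(3,4-dimethoxybenzyl)butane-1,4-diol | OC[C@H](Cc1ccc(OC)c(OC)c1)CCO
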